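**Plan**

1. Labels: ring A = 4‑hydroxyphenyl on the methide carbon C7; ring B = central benzene; ring C = 2,4‑dihydroxyphenyl; ring D = quinone methide ring (C1 = carbonyl carbon, C4 = carbon bearing C7); ring E = 4‑hydroxyphenyl on the alkyne.
2. Cuts, in order: C7–ring A (aryllithium to a diaryl ketone, quinone methide by dehydration); ring D bonds C2–C3 and C4–C5 (Diels–Alder of the ynone C7(=O)–C4≡C3H with a 1‑methoxy‑3‑silyloxybutadiene, then loss of methanol); C7–C4 (ethynyl Grignard to an aldehyde); ring B–ring C (Suzuki–Miyaura); ring B–alkyne (Sonogashira); ring B–CHO (ortho‑lithiation between Br and Cl).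
3. Enabling feature: in ring D the oxygen on C1 is para to C4, and C4 carries C7. With C7 at the ketone level, C3≡C4 is an ynone whose polarisation sends the diene CH2 terminus to C3 and the CH(OMe) terminus to C4, which places the oxygen para. Rings A and D are interchangeable by phenol/quinone methide tautomerism, so the new ring may end as either.
4. Forward order: ring B is armed (CHO between Br and Cl), ring E arrives with the alkyne, ring C by biaryl coupling, the crowded C7 is reached with a slim C2 nucleophile, ring D is grown on the ynone away from the crowded centre, ring A is added last, and acid unmasks everything.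
5. Helpers: C7=O (activator, later the methide carbon), OMe and SiMe3 of the diene (lost on aromatisation), MOM and TBS groups (lost in the last step).
6. Stereochemistry: the target has no stereocentre, no E/Z element (ring D is symmetric about C1–C4) and no fixed biaryl axis; the racemic centres formed in steps 8 and 10 are erased.

Key step: step 10

Remarks: TBS = tert‑butyldimethylsilyl; MOM = methoxymethyl. ArB = 4‑({[tert‑butyl(dimethyl)silyl]oxy}methyl)‑2',4'‑bis(methoxymethoxy)‑3‑{[4‑(methoxymethoxy)phenyl]ethynyl}biphenyl‑2‑yl, i.e. ring B attached through the carbon that lies between the alkyne and ring C. Assumption: (2‑bromo‑4‑chlorophenyl)methanol and 4‑(methoxymethoxy)benzaldehyde are taken as catalogue compounds.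

**Step 1**
Reactants: 1 (2‑bromo‑4‑chlorophenyl)methanol
Product: 2 [(2‑bromo‑4‑chlorophenyl)methoxy](tert‑butyl)dimethylsilane
Conditions: TBSCl, imidazole, DMF, 0 °C to rt
Reagents that add atoms: tert‑butyl(chloro)dimethylsilane (TBSCl), CC(C)(C)[Si](C)(C)Cl
Why: Imidazole‑assisted silylation of the primary benzylic alcohol should mask it against the bases, organometallics and oxidant that follow.

**Step 2**
Reactants: 2 [(2‑bromo‑4‑chlorophenyl)methoxy](tert‑butyl)dimethylsilane
Product: 4 2‑bromo‑3‑({[tert‑butyl(dimethyl)silyl]oxy}methyl)‑6‑chlorobenzaldehyde, via aryllithium 3 (not isolated)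
Conditions: LiN(i‑Pr)2, THF, −78 °C; DMF, −78 to −20 °C; H2O
Reagents that add atoms: N,N‑dimethylformamide, CN(C)C=O
Why: Directed ortho‑metalation should remove the most acidic proton, the one flanked by Br and Cl, to give a 2,6‑dihaloaryllithium that persists at −78 °C and is formylated by DMF.

**Step 3**
Reactants: 5 4‑(methoxymethoxy)benzaldehyde
Product: 6 1‑ethynyl‑4‑(methoxymethoxy)benzene
Conditions: dimethyl (1‑diazo‑2‑oxopropyl)phosphonate, K2CO3, MeOH, 0 °C to rt
Reagents that add atoms: dimethyl (1‑diazo‑2‑oxopropyl)phosphonate, CC(=O)C(=[N+]=[N-])P(=O)(OC)OC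
Why: Seyferth–Gilbert homologation in its Ohira–Bestmann form should turn the non‑enolisable aryl aldehyde into the terminal alkyne under mild base that the MOM ether tolerates.

**Step 4**
Reactants: 4 2‑bromo‑3‑({[tert‑butyl(dimethyl)silyl]oxy}methyl)‑6‑chlorobenzaldehyde; 6 1‑ethynyl‑4‑(methoxymethoxy)benzene
Product: 7 3‑({[tert‑butyl(dimethyl)silyl]oxy}methyl)‑6‑chloro‑2‑{[4‑(methoxymethoxy)phenyl]ethynyl}benzaldehyde
Conditions: PdCl2(PPh3)2 (cat.), CuI (cat.), Et3N, THF, 60 °C
Reagents that add atoms: none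
Why: Sonogashira coupling should occur only at the C–Br bond, because a triphenylphosphine‑ligated zerovalent palladium inserts into the formyl‑activated bromide far faster than into the chloride.

**Step 5**
Reactants: 8 4‑bromobenzene‑1,3‑diol
Product: 9 1‑bromo‑2,4‑bis(methoxymethoxy)benzene
Conditions: MOMCl, i‑Pr2NEt, CH2Cl2, 0 °C to rt
Reagents that add atoms: chloromethyl methyl ether (MOMCl), COCCl
Why: Williamson‑type O‑alkylation of both phenols should give the bis‑acetal, which is stable to base and organometallics and is removed by acid at the end.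

**Step 6**
Reactants: 9 1‑bromo‑2,4‑bis(methoxymethoxy)benzene
Product: 11 2‑[2,4‑bis(methoxymethoxy)phenyl]‑4,4,5,5‑tetramethyl‑1,3,2‑dioxaborolane, via aryllithium 10 (not isolated)
Conditions: n‑BuLi, THF, −78 °C; 2‑isopropoxy‑4,4,5,5‑tetramethyl‑1,3,2‑dioxaborolane, −78 °C to rt; H2O
Reagents that add atoms: 2‑isopropoxy‑4,4,5,5‑tetramethyl‑1,3,2‑dioxaborolane, CC(C)OB1OC(C)(C)C(C)(C)O1
Why: Bromine–lithium exchange is faster at −78 °C than MOM‑directed ortho‑lithiation, and borylation of the aryllithium should give the pinacol boronate with the regiochemistry fixed by the bromide.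

**Step 7**
Reactants: 7 3‑({[tert‑butyl(dimethyl)silyl]oxy}methyl)‑6‑chloro‑2‑{[4‑(methoxymethoxy)phenyl]ethynyl}benzaldehyde; 11 2‑[2,4‑bis(methoxymethoxy)phenyl]‑4,4,5,5‑tetramethyl‑1,3,2‑dioxaborolane
Product: 12 4‑({[tert‑butyl(dimethyl)silyl]oxy}methyl)‑2',4'‑bis(methoxymethoxy)‑3‑{[4‑(methoxymethoxy)phenyl]ethynyl}biphenyl‑2‑carbaldehyde (ArB–CHO)
Conditions: Pd(OAc)2 (cat.), SPhos (cat.), K3PO4, PhMe/H2O, 90 °C
Reagents that add atoms: none
Why: Suzuki–Miyaura coupling with an electron‑rich dialkylbiarylphosphine should activate the formyl‑flanked aryl chloride and accept the ortho‑alkoxy boronate, while aldehyde, alkyne, acetals and silyl ether are inert to aqueous phosphate.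

**Step 8**
Reactants: 12 ArB–CHO
Product: 13 racemic 1‑(ArB)prop‑2‑yn‑1‑ol
Conditions: HC≡CMgBr, THF, 0 °C; H2O
Reagents that add atoms: ethynylmagnesium bromide, C#C[Mg]Br
Why: 1,2‑Addition of the slim, linear alkynyl Grignard reagent should reach the doubly ortho‑substituted aldehyde easily; the new carbinol centre forms racemic and is removed in step 9.

**Step 9**
Reactants: 13 racemic 1‑(ArB)prop‑2‑yn‑1‑ol
Product: 14 1‑(ArB)prop‑2‑yn‑1‑one
Conditions: MnO2, CH2Cl2, rt
Reagents that add atoms: none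
Why: MnO2 oxidises benzylic–propargylic alcohols selectively under neutral conditions, so the terminal ynone should form without loss of MOM or TBS groups and without nucleophiles that could add to it.

**Step 10**
Reactants: 14 1‑(ArB)prop‑2‑yn‑1‑one; 15 (E)‑1‑methoxy‑3‑(trimethylsilyloxy)buta‑1,3‑diene
Product: 18 (4‑hydroxyphenyl)(ArB)methanone, via cycloadduct 16 (not isolated), via aryl silyl ether 17 (not isolated)
Conditions: 15 (3 equiv), PhMe, 80 °C; then K2CO3 (cat.), MeOH, rt
Reagents that add atoms: none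
Why: The electron‑rich diene 15 and the electron‑poor ynone 14 should combine in a thermal, asynchronous normal‑demand Diels–Alder reaction in which the diene CH2 terminus (largest HOMO coefficient) bonds to the terminal alkyne carbon (largest LUMO coefficient, beta to the carbonyl) and the CH(OMe) terminus bonds to the acyl‑bearing alkyne carbon, giving cyclohexa‑1,4‑diene 16. 1,4‑Elimination of methanol from 16 aromatises ring D to the aryl silyl ether 17, and methanolysis of the O–Si bond gives the para‑acylphenol 18. The closest known reaction type is the regiospecific benzannulation of 1‑methoxy‑3‑silyloxybutadienes with acetylenic ketones and propiolates to para‑acylphenols. Ring D is the only ring closed, by an intermolecular [4+2] cycloaddition that makes both new ring bonds in one six‑membered suprafacial transition state. The CH(OMe) carbon of 16 is a transient racemic stereocentre destroyed on aromatisation, so no stereocontrol is needed. The step needs para regioselectivity, secured by the matched polarisation of diene and ynone, and chemoselectivity, secured because only the ynone triple bond is carbonyl‑activated while the diaryl alkyne is unactivated and a ketone C=O does not engage the diene without a Lewis acid.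

**Step 11**
Reactants: 18 (4‑hydroxyphenyl)(ArB)methanone
Product: 19 [4‑(methoxymethoxy)phenyl](ArB)methanone
Conditions: MOMCl, i‑Pr2NEt, CH2Cl2, 0 °C to rt
Reagents that add atoms: chloromethyl methyl ether (MOMCl), COCCl
Why: O‑Alkylation of the acidic para‑acylphenol should prevent a phenoxide from quenching the aryllithium and deactivating the ketone in step 12.

**Step 12**
Reactants: 19 [4‑(methoxymethoxy)phenyl](ArB)methanone; 20 1‑bromo‑4‑(methoxymethoxy)benzene
Product: 22 (ArB)bis[4‑(methoxymethoxy)phenyl]methanol, via aryllithium 21 (not isolated)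
Conditions: 20, n‑BuLi, THF, −78 °C; then 19, −78 to −20 °C; H2O
Reagents that add atoms: none
Why: Bromine–lithium exchange followed by 1,2‑addition of the aryllithium to the non‑enolisable diaryl ketone should give the triarylmethanol, whose carbinol carbon bears two identical aryl groups and is therefore not a stereocentre.

**Step 13**
Reactants: 22 (ArB)bis[4‑(methoxymethoxy)phenyl]methanol
Product: 24 Selaginellin F, via hexahydroxy triarylmethanol 23 (not isolated)
Conditions: HCl (cat., aq), MeOH/THF, 45 °C; neutral aqueous work‑up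
Reagents that add atoms: none
Why: Acid‑catalysed acetal exchange and desilylation should free all six hydroxyl groups, and ionisation of the tertiary carbinol to the bis(4‑hydroxyphenyl)carbenium ion followed by loss of a phenolic proton should give the quinone methide (fuchsone‑type dehydration).

**Compound list**

1 | (2‑bromo‑4‑chlorophenyl)methanol | OCc1ccc(Cl)cc1Br | starting material
2 | [(2‑bromo‑4‑chlorophenyl)methoxy](tert‑butyl)dimethylsilane | CC(C)(C)[Si](C)(C)OCc1ccc(Cl)cc1Br | intermediate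
3 | [2‑bromo‑3‑({[tert‑butyl(dimethyl)silyl]oxy}methyl)‑6‑chlorophenyl]lithium (not isolated) | CC(C)(C)[Si](C)(C)OCc1ccc(Cl)c([Li])c1Br | intermediate
4 | 2‑bromo‑3‑({[tert‑butyl(dimethyl)silyl]oxy}methyl)‑6‑chlorobenzaldehyde | CC(C)(C)[Si](C)(C)OCc1ccc(Cl)c(C=O)c1Br | intermediate
5 | 4‑(methoxymethoxy)benzaldehyde | COCOc1ccc(C=O)cc1 | starting material
6 | 1‑ethynyl‑4‑(methoxymethoxy)benzene | COCOc1ccc(C#C)cc1 | intermediate
7 | 3‑({[tert‑butyl(dimethyl)silyl]oxy}methyl)‑6‑chloro‑2‑{[4‑(methoxymethoxy)phenyl]ethynyl}benzaldehyde | CC(C)(C)[Si](C)(C)OCc1ccc(Cl)c(C=O)c1C#Cc1ccc(OCOC)cc1 | intermediate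
8 | 4‑bromobenzene‑1,3‑diol | Oc1ccc(Br)c(O)c1 | starting material
9 | 1‑bromo‑2,4‑bis(methoxymethoxy)benzene | COCOc1ccc(Br)c(OCOC)c1 | intermediate
10 | [2,4‑bis(methoxymethoxy)phenyl]lithium (not isolated) | COCOc1ccc([Li])c(OCOC)c1 | intermediate
11 | 2‑[2,4‑bis(methoxymethoxy)phenyl]‑4,4,5,5‑tetramethyl‑1,3,2‑dioxaborolane | COCOc1ccc(B2OC(C)(C)C(C)(C)O2)c(OCOC)c1 | intermediate
12 | 4‑({[tert‑butyl(dimethyl)silyl]oxy}methyl)‑2',4'‑bis(methoxymethoxy)‑3‑{[4‑(methoxymethoxy)phenyl]ethynyl}biphenyl‑2‑carbaldehyde (ArB–CHO) | CC(C)(C)[Si](C)(C)OCc1ccc(-c2ccc(OCOC)cc2OCOC)c(C=O)c1C#Cc1ccc(OCOC)cc1 | intermediate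
13 | racemic 1‑(ArB)prop‑2‑yn‑1‑ol | CC(C)(C)[Si](C)(C)OCc1ccc(-c2ccc(OCOC)cc2OCOC)c(C(O)C#C)c1C#Cc1ccc(OCOC)cc1 | intermediate
14 | 1‑(ArB)prop‑2‑yn‑1‑one | CC(C)(C)[Si](C)(C)OCc1ccc(-c2ccc(OCOC)cc2OCOC)c(C(=O)C#C)c1C#Cc1ccc(OCOC)cc1 | intermediate
15 | (E)‑1‑methoxy‑3‑(trimethylsilyloxy)buta‑1,3‑diene | CO/C=C/C(=C)O[Si](C)(C)C | starting material
16 | racemic (ArB)[6‑methoxy‑4‑(trimethylsilyloxy)cyclohexa‑1,4‑dien‑1‑yl]methanone (not isolated) | CC(C)(C)[Si](C)(C)OCc1ccc(-c2ccc(OCOC)cc2OCOC)c(C(=O)C2=CCC(O[Si](C)(C)C)=CC2OC)c1C#Cc1ccc(OCOC)cc1 | intermediate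
17 | (ArB){4‑[(trimethylsilyl)oxy]phenyl}methanone (not isolated) | CC(C)(C)[Si](C)(C)OCc1ccc(-c2ccc(OCOC)cc2OCOC)c(C(=O)c2ccc(O[Si](C)(C)C)cc2)c1C#Cc1ccc(OCOC)cc1 | intermediate
18 | (4‑hydroxyphenyl)(ArB)methanone | CC(C)(C)[Si](C)(C)OCc1ccc(-c2ccc(OCOC)cc2OCOC)c(C(=O)c2ccc(O)cc2)c1C#Cc1ccc(OCOC)cc1 | intermediate
19 | [4‑(methoxymethoxy)phenyl](ArB)methanone | CC(C)(C)[Si](C)(C)OCc1ccc(-c2ccc(OCOC)cc2OCOC)c(C(=O)c2ccc(OCOC)cc2)c1C#Cc1ccc(OCOC)cc1 | intermediate
20 | 1‑bromo‑4‑(methoxymethoxy)benzene | COCOc1ccc(Br)cc1 | starting material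
21 | [4‑(methoxymethoxy)phenyl]lithium (not isolated) | COCOc1ccc([Li])cc1 | intermediate
22 | (ArB)bis[4‑(methoxymethoxy)phenyl]methanol | CC(C)(C)[Si](C)(C)OCc1ccc(-c2ccc(OCOC)cc2OCOC)c(C(O)(c2ccc(OCOC)cc2)c2ccc(OCOC)cc2)c1C#Cc1ccc(OCOC)cc1 | intermediate
23 | {2',4'‑dihydroxy‑4‑(hydroxymethyl)‑3‑[(4‑hydroxyphenyl)ethynyl]biphenyl‑2‑yl}bis(4‑hydroxyphenyl)methanol (not isolated) | OCc1ccc(-c2ccc(O)cc2O)c(C(O)(c2ccc(O)cc2)c2ccc(O)cc2)c1C#Cc1ccc(O)cc1 | intermediate
24 | Selaginellin F, 4‑[{2',4'‑dihydroxy‑4‑(hydroxymethyl)‑3‑[(4‑hydroxyphenyl)ethynyl]biphenyl‑2‑yl}(4‑hydroxyphenyl)methylidene]cyclohexa‑2,5‑dien‑1‑one | O=C1C=CC(=C(c2ccc(O)cc2)c2c(-c3ccc(O)cc3O)ccc(CO)c2C#Cc2ccc(O)cc2)C=C1 | target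

**Totals**

Total step count: 13. Longest linear sequence: 10 steps (1, 2, 4, 7, 8, 9, 10, 11, 12, 13).

**Steps most likely to fail**

Step 12. The carbonyl of 19 is shielded by two ortho substituents and deactivated by the para‑alkoxyphenyl group, so addition may stall, or the lithium alkoxide may add to the neighbouring alkyne on warming. The fallback sets out from 18 and replaces carbonyl addition by conjugate arylation and oxidation. NaBH4 in MeOH/THF should reduce 18 to the racemic benzhydrol (4‑hydroxyphenyl)(ArB)methanol F1. Catalytic TsOH with excess phenol in CH2Cl2 at 0 °C should dehydrate F1 to its para‑quinone methide and trap it by para‑selective Friedel–Crafts 1,6‑addition, giving the triarylmethane 4,4'‑[(ArB)methylene]diphenol F2. DDQ should abstract hydride from the triaryl C–H to give the protected quinone methide 4‑[(ArB)(4‑hydroxyphenyl)methylidene]cyclohexa‑2,5‑dien‑1‑one F3. Treating F3 under the conditions of step 13 should return to the route at 24.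

Step 10. The terminal ynone may polymerise or be consumed by adventitious nucleophiles, and the diene may hydrolyse, before cycloaddition is complete. The fallback sets out from 12: aryllithium 21 (from 20 and n‑BuLi, THF, −78 °C) should add to the aldehyde to give the racemic benzhydrol [4‑(methoxymethoxy)phenyl](ArB)methanol F4, and MnO2 oxidation of F4 should return to the route at 19.

Step 7. Protodeboronation of the electron‑rich ortho‑alkoxy boronate 11 may outrun transmetalation at the hindered chloride. The fallback sets out from 7 and reverses the roles of the partners. Miyaura borylation (B2pin2, Pd(OAc)2, XPhos, KOAc, dioxane, 100 °C) should give 3‑({[tert‑butyl(dimethyl)silyl]oxy}methyl)‑2‑{[4‑(methoxymethoxy)phenyl]ethynyl}‑6‑(4,4,5,5‑tetramethyl‑1,3,2‑dioxaborolan‑2‑yl)benzaldehyde F5. Suzuki–Miyaura coupling of F5 with bromide 9 (Pd(OAc)2, SPhos, K3PO4) should return to the route at 12.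

**Further compounds**

F1 | step 12 | racemic (4‑hydroxyphenyl)(ArB)methanol | CC(C)(C)[Si](C)(C)OCc1ccc(-c2ccc(OCOC)cc2OCOC)c(C(O)c2ccc(O)cc2)c1C#Cc1ccc(OCOC)cc1
F2 | step 12 | 4,4'‑[(ArB)methylene]diphenol | CC(C)(C)[Si](C)(C)OCc1ccc(-c2ccc(OCOC)cc2OCOC)c(C(c2ccc(O)cc2)c2ccc(O)cc2)c1C#Cc1ccc(OCOC)cc1
F3 | step 12 | 4‑[(ArB)(4‑hydroxyphenyl)methylidene]cyclohexa‑2,5‑dien‑1‑one | CC(C)(C)[Si](C)(C)OCc1ccc(-c2ccc(OCOC)cc2OCOC)c(C(c2ccc(O)cc2)=C2C=CC(=O)C=C2)c1C#Cc1ccc(OCOC)cc1
F4 | step 10 | racemic [4‑(methoxymethoxy)phenyl](ArB)methanol | CC(C)(C)[Si](C)(C)OCc1ccc(-c2ccc(OCOC)cc2OCOC)c(C(O)c2ccc(OCOC)cc2)c1C#Cc1ccc(OCOC)cc1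
F5 | step 7 | 3‑({[tert‑butyl(dimethyl)silyl]oxy}methyl)‑2‑{[4‑(methoxymethoxy)phenyl]ethynyl}‑6‑(4,4,5,5‑tetramethyl‑1,3,2‑dioxaborolan‑2‑yl)benzaldehyde | CC(C)(C)[Si](C)(C)OCc1ccc(B2OC(C)(C)C(C)(C)O2)c(C=O)c1C#Cc1ccc(OCOC)cc1
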